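- A chance of 0.0428 is where I start: in the summer run, which is this flask followed so far, that is the last product reading per partner charged, so I read it as the selectivity of one partner molecule for product.

| setting | summer | dawn | flask |
|---|---|---|---|
| starting material | 0.011 M | 0.0074 M | 0.011 M |
| partner | 0.055 M | 0.055 M | 0.0550 M |
| free catalyst | 0.18 mM | 0.18 mM | 0.18 mM |
| remark | the very flask that is asked about, followed so far | run made earlier |  |

- summer (time / h: product / %, starting material / %): 3.00: 6.9, 94.1; 5.00: 10.1, 90.8; 8.00: 15.4, 85.9; 12.0: 16.4, 82.2; 20.0: 21.0, 79.4; 30.0: 21.2, 77.3; 40.0: 21.4, 77.6
- dawn (time / d: product / %, starting material / %): 0.333: 14.0, 84.3; 0.833: 23.3, 78.4; 1.67: 25.3, 73.6; 2.50: 24.2, 75.0; 4.00: 23.3, 74.4; 5.00: 26.3, 74.0; 6.00: 25.4, 74.0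

(each reading ± 1 percentage point)

- no earlier run changes the charge of free catalyst; that part of a forecast is a guess
- no earlier run changes the charge of partner; that part of a forecast is a guess

- apparent order in partner when 10% of the starting material are converted (percent change of the rate of making product for one percent more partner charged)
- factor on the rate of making product when 10% of the starting material are converted if free catalyst is charged twice over

- I turn the question round. Taking one partner for each starting material, for the flask to finish that chance must reach 0.200, the starting material per partner charged, and the reading stands lower. So I suppose that nearly all of the partner leaves by another fork, at a pace of its own, and that the stall marks partner gone.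
- If the rate is first order in starting material and in partner, and the catalyst holds steady, the logarithm of the starting material remaining falls in step with partner lost by that other fork. My spent share, the logarithm at the mark over the logarithm at the stall, is then 0.438: the part of the partner I reckon gone when the mark is reached.
- On the same suppositions I take the spent share as inversely proportional to partner charged times catalyst charged, which no run tests, and the rate at the mark as going with partner charged, catalyst charged and one minus the share. The order is then one over one minus the spent share, 1.78, and doubling catalyst gives two minus the share over one minus the share, 2.78. Plain values of one and two need a share near zero, and this flask reads 0.438.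
- The forecast gives lower values, 1.2 and 1.95, and in its words: “Catalyst should act on both directions”.
- The flask gives an order of 1.7 and a factor of 2.59, against my 1.78 and 2.78.

    partner → decomposed reagent (k = 0.0840 h⁻¹)
    2 free catalyst → spent catalyst (k = 47.0 M⁻¹ h⁻¹)
    starting material + partner + free catalyst → product + free catalyst, rate k3*[starting material]*[partner]*[free catalyst]/(1 + ([starting material]/sat3)) (26.0 mM, k = 3700 M⁻² h⁻¹)

- At the start, partner goes to decomposed reagent 16 times as fast as it goes to product. The dawn run reads 25.4% product at 6.00 d, so its spent share at the same mark is 0.360, smaller than this flask's, and its order by the same rule is 1.56.

All runs are calculated with made-up constants, and the scatter is random.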